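**Retrosynthetic overview**
1. Target 21 ⇐ benzyl ether 20 (O-debenzylation, last step).
2. 20 ⇐ open-chain diyne 17 + vinyl acetate: one Rh-catalysed [2+2+2] cyclotrimerisation builds benzene ring D from the aryl ethynyl ether, the but-3-ynyl alkyne and a C2 unit. Because the two alkynes are the chain termini, the same operation closes the 19-membered macrocycle.
3. 17 ⇐ 14 (dichlorovinyl ether → ethynyl ether) ⇐ aldehyde 10 (propargylation, benzylic deoxygenation).
4. 10 ⇐ aryl bromide 8 + isovanillin (Ullmann ether, rings A–O–B); 8 ⇐ phenol 5 + trichloroethylene.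
5. 5 ⇐ 4-(benzyloxy)-3-hydroxybenzaldehyde + diethyl (4-bromobenzyl)phosphonate (olefination, diimide; bibenzyl B–C). Ring order: A, B and C are bought; D and the macrocycle form together in step 8.

Assumption: the SMILES carries no stereodescriptor and the molecule has no stereogenic centre, so the macrocycle is treated as conformationally mobile and achiral and no enantiocontrol is needed.

**Route**

Step 1
Reactants: 1 4-(benzyloxy)-3-hydroxybenzaldehyde; 2 diethyl (4-bromobenzyl)phosphonate
Product: 4 (E)-2-(benzyloxy)-5-[2-(4-bromophenyl)ethenyl]phenol, via potassium phosphonate carbanion 3 (not isolated)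
Conditions: KOtBu (2.2 equiv), THF, 0 °C → rt; aq. HCl work-up
Reagents that add atoms: none
Why: Horner–Wadsworth–Emmons olefination of the aryl aldehyde (present as its phenoxide) with the benzylic phosphonate carbanion gives the (E)-stilbene; no stereocentre is formed and the alkene is removed in step 2.

Step 2
Reactants: 4 (E)-2-(benzyloxy)-5-[2-(4-bromophenyl)ethenyl]phenol
Product: 5 2-(benzyloxy)-5-[2-(4-bromophenyl)ethyl]phenol
Conditions: TsNHNH2 (6 equiv), NaOAc (8 equiv), DME/H2O, reflux
Reagents that add atoms: none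
Why: Diimide reduction transfers H2 to the stilbene C=C in a concerted syn addition and leaves the aryl bromide and the benzyl ether intact, which hydrogenation over Pd would not.

Step 3
Reactants: 5 2-(benzyloxy)-5-[2-(4-bromophenyl)ethyl]phenol; 6 trichloroethylene
Product: 8 1-(benzyloxy)-4-[2-(4-bromophenyl)ethyl]-2-{[(E)-1,2-dichloroethenyl]oxy}benzene, via dichloroacetylene 7 (not isolated)
Conditions: K2CO3, DMF, 70 °C
Reagents that add atoms: none
Why: Base-induced dehydrochlorination of trichloroethylene gives dichloroacetylene, to which the phenoxide adds in anti fashion to give the (E)-1,2-dichlorovinyl ether, the standard precursor of an aryl ethynyl ether, which also masks this phenol through steps 4–6.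

Step 4
Reactants: 8 1-(benzyloxy)-4-[2-(4-bromophenyl)ethyl]-2-{[(E)-1,2-dichloroethenyl]oxy}benzene; 9 isovanillin (3-hydroxy-4-methoxybenzaldehyde)
Product: 10 3-{4-[2-(4-(benzyloxy)-3-{[(E)-1,2-dichloroethenyl]oxy}phenyl)ethyl]phenoxy}-4-methoxybenzaldehyde
Conditions: CuI (copper iodide, 10 mol%), picolinic acid (20 mol%), K3PO4, DMSO, 90 °C
Reagents that add atoms: none
Why: Ligand-accelerated Ullmann diaryl ether synthesis couples the unactivated aryl bromide with the isovanillin phenol, the vinylic C–Cl bonds being much less reactive towards copper than the aryl C–Br bond.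

Step 5
Reactants: 10 3-{4-[2-(4-(benzyloxy)-3-{[(E)-1,2-dichloroethenyl]oxy}phenyl)ethyl]phenoxy}-4-methoxybenzaldehyde; 11 propargyl bromide (3-bromoprop-1-yne)
Product: 13 racemic 1-(3-{4-[2-(4-(benzyloxy)-3-{[(E)-1,2-dichloroethenyl]oxy}phenyl)ethyl]phenoxy}-4-methoxyphenyl)but-3-yn-1-ol, via allenylzinc bromide 12 (not isolated)
Conditions: Zn dust, THF/sat. aq. NH4Cl, 0 °C → rt
Reagents that add atoms: none
Why: Barbier propargylation: the allenylzinc species adds to the aldehyde through a six-membered SE2′ transition state to give the homopropargylic alcohol; the carbinol centre is racemic and is removed in step 6.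

Step 6
Reactants: 13 racemic 1-(3-{4-[2-(4-(benzyloxy)-3-{[(E)-1,2-dichloroethenyl]oxy}phenyl)ethyl]phenoxy}-4-methoxyphenyl)but-3-yn-1-ol
Product: 14 1-(benzyloxy)-4-(2-{4-[5-(but-3-yn-1-yl)-2-methoxyphenoxy]phenyl}ethyl)-2-{[(E)-1,2-dichloroethenyl]oxy}benzene
Conditions: Et3SiH, TFA, CH2Cl2, 0 °C
Reagents that add atoms: none
Why: Ionic hydrogenation: the benzylic alcohol ionises readily (cation para to the methoxy group) and is reduced by hydride transfer from the silane, which deletes the only stereocentre while the electron-poor dichlorovinyl ether and the alkyne survive the short cold acid exposure.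

Step 7
Reactants: 14 1-(benzyloxy)-4-(2-{4-[5-(but-3-yn-1-yl)-2-methoxyphenoxy]phenyl}ethyl)-2-{[(E)-1,2-dichloroethenyl]oxy}benzene
Product: 17 1-(benzyloxy)-4-(2-{4-[5-(but-3-yn-1-yl)-2-methoxyphenoxy]phenyl}ethyl)-2-(ethynyloxy)benzene, via chloroethynyl ether 15 (not isolated), via dilithium diacetylide 16 (not isolated)
Conditions: n-BuLi (3.5 equiv), THF, −78 → −40 °C; then H2O, −78 °C; crude 17 used at once
Reagents that add atoms: none
Why: Standard dichlorovinyl-ether route to ynol ethers: n-BuLi removes the vinylic proton and LiCl is eliminated to the chloroethynyl ether, chlorine–lithium exchange gives the lithium acetylide, and the water quench returns both terminal alkynes (the but-3-ynyl C–H is simply deprotonated and reprotonated).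

Step 8
Reactants: 17 1-(benzyloxy)-4-(2-{4-[5-(but-3-yn-1-yl)-2-methoxyphenoxy]phenyl}ethyl)-2-(ethynyloxy)benzene; 18 vinyl acetate
Product: 20 O-benzyl macrocycle (the benzyl ether of 21 at the ring C phenol), via acetoxycyclohexadiene 19 (not isolated)
Conditions: [Rh(cod)2]BF4/H8-BINAP (10 mol%, activated with H2), vinyl acetate (20 equiv)/CH2Cl2, 17 added by syringe pump over 12 h (final 2 mM), rt
Reagents that add atoms: none
Why: Proposed new method: on the cationic monovalent-rhodium/H8-BINAP centre the two terminal alkynes of 17 should couple head-to-tail (a terminal alkyne carbon bonding to the oxygen-bearing or internal carbon of its partner, the polarity pattern seen in cyclotrimerisations of aryl ethynyl ethers) to a macrocyclic rhodacyclopentadiene that inserts vinyl acetate, reductively eliminates to 19 and aromatises by loss of AcOH, so that the 1,3-disubstituted ring D and the 19-membered ring close together with no stereocentre remaining; the closest known reactions are rhodium-catalysed [2+2+2] cross-cyclotrimerisations of aryl ethynyl ethers, [2+2+2] macrocyclisations of α,ω-diynes to cyclophanes and the use of enol acetates as acetylene equivalents, while slow addition suppresses intermolecular alkyne coupling and an alkene partner cannot cap a single alkyne.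

Step 9
Reactants: 20 O-benzyl macrocycle
Product: 21 target macrocycle CNP0132125.0
Conditions: H2 (1 atm), Pd/C, EtOAc/MeOH, rt
Reagents that add atoms: none
Why: Catalytic hydrogenolysis cleaves the benzyl ether to the free ring C phenol and leaves the diaryl ethers, the methyl ether and the bibenzyl bridges untouched.

**Compound list**
1 | 4-(benzyloxy)-3-hydroxybenzaldehyde | O=Cc1ccc(OCc2ccccc2)c(O)c1 | starting material
2 | diethyl (4-bromobenzyl)phosphonate | CCOP(=O)(Cc1ccc(Br)cc1)OCC | starting material
3 | potassium salt of the benzylic carbanion of 2 | [K+].CCOP(=O)([CH-]c1ccc(Br)cc1)OCC | intermediate (not isolated)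
4 | (E)-2-(benzyloxy)-5-[2-(4-bromophenyl)ethenyl]phenol | Oc1cc(/C=C/c2ccc(Br)cc2)ccc1OCc1ccccc1 | intermediate
5 | 2-(benzyloxy)-5-[2-(4-bromophenyl)ethyl]phenol | Oc1cc(CCc2ccc(Br)cc2)ccc1OCc1ccccc1 | intermediate
6 | trichloroethylene | ClC=C(Cl)Cl | starting material
7 | dichloroacetylene | ClC#CCl | intermediate (not isolated)
8 | 1-(benzyloxy)-4-[2-(4-bromophenyl)ethyl]-2-{[(E)-1,2-dichloroethenyl]oxy}benzene | Brc1ccc(CCc2ccc(OCc3ccccc3)c(O/C(Cl)=C\Cl)c2)cc1 | intermediate
9 | isovanillin (3-hydroxy-4-methoxybenzaldehyde) | COc1ccc(C=O)cc1O | starting material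
10 | 3-{4-[2-(4-(benzyloxy)-3-{[(E)-1,2-dichloroethenyl]oxy}phenyl)ethyl]phenoxy}-4-methoxybenzaldehyde | COc1ccc(C=O)cc1Oc1ccc(CCc2ccc(OCc3ccccc3)c(O/C(Cl)=C\Cl)c2)cc1 | intermediate
11 | propargyl bromide (3-bromoprop-1-yne) | BrCC#C | starting material
12 | allenylzinc bromide | C=C=C[Zn]Br | intermediate (not isolated)
13 | 1-(3-{4-[2-(4-(benzyloxy)-3-{[(E)-1,2-dichloroethenyl]oxy}phenyl)ethyl]phenoxy}-4-methoxyphenyl)but-3-yn-1-ol, racemic | COc1ccc(C(O)CC#C)cc1Oc1ccc(CCc2ccc(OCc3ccccc3)c(O/C(Cl)=C\Cl)c2)cc1 | intermediate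
14 | 1-(benzyloxy)-4-(2-{4-[5-(but-3-yn-1-yl)-2-methoxyphenoxy]phenyl}ethyl)-2-{[(E)-1,2-dichloroethenyl]oxy}benzene | COc1ccc(CCC#C)cc1Oc1ccc(CCc2ccc(OCc3ccccc3)c(O/C(Cl)=C\Cl)c2)cc1 | intermediate
15 | chloroethynyl ether of 14 with the but-3-ynyl group as its lithium acetylide | [Li]C#CCCc1ccc(OC)c(Oc2ccc(CCc3ccc(OCc4ccccc4)c(OC#CCl)c3)cc2)c1 | intermediate (not isolated)
16 | dilithium diacetylide of 17 | [Li]C#CCCc1ccc(OC)c(Oc2ccc(CCc3ccc(OCc4ccccc4)c(OC#C[Li])c3)cc2)c1 | intermediate (not isolated)
17 | 1-(benzyloxy)-4-(2-{4-[5-(but-3-yn-1-yl)-2-methoxyphenoxy]phenyl}ethyl)-2-(ethynyloxy)benzene | C#CCCc1ccc(OC)c(Oc2ccc(CCc3ccc(OCc4ccccc4)c(OC#C)c3)cc2)c1 | intermediate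
18 | vinyl acetate | C=COC(C)=O | starting material
19 | macrocyclic 5-acetoxycyclohexa-1,3-diene (ring D before loss of AcOH; racemic, drawn as one of two convergent acetate regioisomers) | COc1ccc2cc1Oc1ccc(cc1)CCc1ccc(OCc3ccccc3)c(c1)OC1=CC(OC(C)=O)CC(=C1)CC2 | intermediate (not isolated)
20 | O-benzyl macrocycle (21 with OCH2Ph in place of OH on ring C) | COc1ccc2cc1Oc1ccc(cc1)CCc1ccc(OCc3ccccc3)c(c1)Oc1cccc(c1)CC2 | intermediate
21 | target macrocycle CNP0132125.0 (19-membered bis(bibenzyl) diether; ring A 4-methoxy, ring B para-phenylene, ring C 4-hydroxy, ring D meta-phenylene; no stereocentre) | COc1ccc2cc1Oc1ccc(cc1)CCc1ccc(O)c(c1)Oc1cccc(c1)CC2 | target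

**Step count and risks**
Total steps: 9. Longest linear sequence: 9 (1 → 21); every other input is a purchased reagent.

Most likely to fail, in order:

Step 8. The macrocyclising three-component [2+2+2] has no direct precedent for an ynol ether/alkyl alkyne pair. It may give oligomers, the 1,4- or 1,2-regioisomer of ring D, or lose the ynol ether to the AcOH released. The fallback gives up the de novo construction of ring D, sets out from phenol 5 and returns at 21. Chan–Lam–Evans coupling of 5 with (3-formylphenyl)boronic acid (Cu(OAc)2, pyridine, 4 Å sieves, CH2Cl2, air, rt) gives 3-{2-(benzyloxy)-5-[2-(4-bromophenyl)ethyl]phenoxy}benzaldehyde F1. Ullmann coupling of F1 with isovanillin 9 under the step 4 conditions gives the dialdehyde 3-{4-[2-(4-(benzyloxy)-3-(3-formylphenoxy)phenyl)ethyl]phenoxy}-4-methoxybenzaldehyde F2. Intramolecular McMurry coupling with low-valent titanium (TiCl4, Zn, pyridine, THF, reflux, high dilution) gives the macrocyclic stilbene F3 as an E/Z mixture. H2 over Pd/C then saturates the alkene and removes the benzyl group to give 21 directly.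

Step 7. The terminal aryl ethynyl ether is acid- and concentration-sensitive, and n-BuLi may also lithiate next to the benzyl or diaryl ether. The fallback sets out from 14 and returns at 17, carrying the ynol ether in masked, isolable form. After the same lithiation the dilithium species is quenched with Me3SiCl to give 1-(benzyloxy)-4-(2-{4-[2-methoxy-5-(4-(trimethylsilyl)but-3-yn-1-yl)phenoxy]phenyl}ethyl)-2-{[(trimethylsilyl)ethynyl]oxy}benzene F4, which can be chromatographed and stored. Both silyl groups are removed with K2CO3 in MeOH/THF at 0 °C immediately before the cyclisation, delivering 17 as a fresh solution.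

Step 4. Hot basic Ullmann conditions may degrade the dichlorovinyl ether or stall on the unactivated bromide. The fallback sets out from 8 and returns at 10, replacing the hot aryl-halide coupling by a room-temperature oxidative coupling of an arylboron compound. Miyaura borylation of 8 (PdCl2(dppf), B2pin2, KOAc, dioxane, 80 °C) gives 2-{4-[2-(4-(benzyloxy)-3-{[(E)-1,2-dichloroethenyl]oxy}phenyl)ethyl]phenyl}-4,4,5,5-tetramethyl-1,3,2-dioxaborolane F5. Chan–Lam–Evans coupling of F5 with isovanillin 9 (Cu(OAc)2, pyridine, B(OH)3, 4 Å sieves, MeCN, air, rt) then gives 10.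

**Further compounds**
F1 | step 8 | 3-{2-(benzyloxy)-5-[2-(4-bromophenyl)ethyl]phenoxy}benzaldehyde | O=Cc1cccc(Oc2cc(CCc3ccc(Br)cc3)ccc2OCc2ccccc2)c1
F2 | step 8 | 3-{4-[2-(4-(benzyloxy)-3-(3-formylphenoxy)phenyl)ethyl]phenoxy}-4-methoxybenzaldehyde | COc1ccc(C=O)cc1Oc1ccc(CCc2ccc(OCc3ccccc3)c(Oc3cccc(C=O)c3)c2)cc1
F3 | step 8 | macrocyclic stilbene (20 with CH=CH in place of the CH2CH2 bridge between rings D and A; E/Z mixture) | COc1ccc2cc1Oc1ccc(cc1)CCc1ccc(OCc3ccccc3)c(c1)Oc1cccc(c1)C=C2
F4 | step 7 | 1-(benzyloxy)-4-(2-{4-[2-methoxy-5-(4-(trimethylsilyl)but-3-yn-1-yl)phenoxy]phenyl}ethyl)-2-{[(trimethylsilyl)ethynyl]oxy}benzene | COc1ccc(CCC#C[Si](C)(C)C)cc1Oc1ccc(CCc2ccc(OCc3ccccc3)c(OC#C[Si](C)(C)C)c2)cc1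
F5 | step 4 | 2-{4-[2-(4-(benzyloxy)-3-{[(E)-1,2-dichloroethenyl]oxy}phenyl)ethyl]phenyl}-4,4,5,5-tetramethyl-1,3,2-dioxaborolane | CC1(C)OB(OC1(C)C)c1ccc(CCc2ccc(OCc3ccccc3)c(O/C(Cl)=C\Cl)c2)cc1
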